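**Assumption:** names, SMILES and CIP descriptors of 11–13 use the enol tautomer written in the target SMILES; Eschenmoser's chloride 5 and the lactamide iodoarene of step 5 are bought.

## Retrosynthetic overview

1. Target 13 ⇒ aspidinol 4 + chiral Mannich base 11. The CH2 bridge is closed last: 11 loses Me2NH to give the 6-methylene trione 12, which C-alkylates 4.
2. 11 ⇒ 6 + allylsilane 9 (key step). The quaternary C4–CH2 bond joins two normally nucleophilic carbons: the methyl-bearing ring carbon of 6 becomes an enolonium (phenoxenium) carbon on a chiral aryl-λ3-iodane and is attacked by 9 (SE2′, linear prenyl). This dearomatises ring A and sets (R).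
3. 6 and 4 ⇒ common ketone 3 (aminomethylation / para-O-methylation); 3 ⇒ 1 + 2; 9 ⇒ prenyl chloride 7 + Me3SiCl.
4. Rings: none is built. Both six-membered rings come from 1; ring B stays aromatic, ring A is dearomatised in step 5.

## Route

Step 1
Reactants: 1 2-methylbenzene-1,3,5-triol (2-methylphloroglucinol); 2 butanoic acid
Product: 3 1-(2,4,6-trihydroxy-3-methylphenyl)butan-1-one
Conditions: BF3·OEt2 (solvent), 80 °C, 3 h; then aq. NaOAc, rt
Reagents that add atoms: none
Why: Friedel–Crafts C-acylation; the two free ring positions of 1 are equivalent and the BF2-chelated ketone is deactivated, so only the mono-ketone forms.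

Step 2
Reactants: 3 1-(2,4,6-trihydroxy-3-methylphenyl)butan-1-one
Product: 4 1-(2,6-dihydroxy-4-methoxy-3-methylphenyl)butan-1-one (aspidinol)
Conditions: Me2SO4 (1.0 equiv), K2CO3 (1.1 equiv), acetone, 40 °C
Reagents that add atoms: dimethyl sulfate, COS(=O)(=O)OC
Why: Williamson O-methylation; the 4-OH para to the ketone is the most acidic and the only one not hydrogen-bonded to the carbonyl, so one equivalent of reagent methylates it selectively.

Step 3
Reactants: 3 1-(2,4,6-trihydroxy-3-methylphenyl)butan-1-one; 5 N,N-dimethylmethyleneiminium chloride (Eschenmoser's chloride)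
Product: 6 1-{3-[(dimethylamino)methyl]-2,4,6-trihydroxy-5-methylphenyl}butan-1-one
Conditions: MeCN, 0 °C → rt, 2 h; pH 7 phosphate work-up, zwitterion filtered
Reagents that add atoms: none
Why: Mannich aminomethylation at the only free ring C–H; the preformed iminium salt avoids formaldehyde-derived methylene-bis dimers, and the CH2NMe2 group later blocks this carbon and delivers the bridge carbon.

Step 4
Reactants: 7 1-chloro-3-methylbut-2-ene (prenyl chloride)
Product: 9 trimethyl(2-methylbut-3-en-2-yl)silane, via prenylmagnesium chloride 8 (not isolated)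
Conditions: Mg (1.5 equiv), Me3SiCl (1.2 equiv), THF, 0–10 °C, slow addition of 7 (Barbier); fractional distillation
Reagents that add atoms: chlorotrimethylsilane, C[Si](C)(C)Cl
Why: Barbier–Grignard silylation; the allylic Grignard is silylated at its γ-carbon (SE2′, cyclic transition state) to give the tertiary allylsilane, and the minor linear prenylsilane is removed by distillation.

Step 5
Reactants: 6 1-{3-[(dimethylamino)methyl]-2,4,6-trihydroxy-5-methylphenyl}butan-1-one; 9 trimethyl(2-methylbut-3-en-2-yl)silane
Product: 11 (4R)-2-butanoyl-6-[(dimethylamino)methyl]-3,5-dihydroxy-4-methyl-4-(3-methylbut-2-en-1-yl)cyclohexa-2,5-dien-1-one, via aryloxy-λ3-iodane 10 (not isolated)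
Conditions: C2-symmetric 2,2′-[(2-iodo-1,3-phenylene)bis(oxy)]bis[N-(2,4,6-trimethylphenyl)propanamide] (1.1 equiv, recovered; the enantiomer that delivers the 4R dienone), mCPBA (1.05 equiv), CH2Cl2–AcOH 10:1, rt, 12 h; then HFIP, −40 °C, 6 (1.0 equiv), 15 min; then 9 (3 equiv), −40 → −20 °C, 6 h; 11 recrystallised
Reagents that add atoms: none
Why: Proposed new method: the chiral diacetoxy-λ3-iodane made in the flask exchanges acetate for the 4-phenolate oxygen of zwitterion 6 (the only oxygen not chelated to the ketone), which turns the flanking methyl-bearing carbon into an enolonium/phenoxenium carbon; the terminal CH2 of 9 attacks it in an SE2′ (Hosomi–Sakurai-type) step with loss of Me3Si and the iodoarene, giving a linear prenyl group, while the CH2NHMe2+-bearing ortho carbon is inductively deactivated and more hindered; the helical lactamide arms of the iodane shield one ring face, and with arms of the appropriate handedness attack on the open face gives the (4R) quaternary centre; the closest known reaction types are iodine(III)-mediated oxidative allylation of 2-alkylarenols and of ketone enolonium species with allylsilanes, and enantioselective ortho-dearomatisation of phenols with this class of chiral iodoarenes.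

Step 6
Reactants: 11 (4R)-2-butanoyl-6-[(dimethylamino)methyl]-3,5-dihydroxy-4-methyl-4-(3-methylbut-2-en-1-yl)cyclohexa-2,5-dien-1-one; 4 1-(2,6-dihydroxy-4-methoxy-3-methylphenyl)butan-1-one (aspidinol)
Product: 13 (4R)-2-butanoyl-6-[(3-butanoyl-2,4-dihydroxy-6-methoxy-5-methylphenyl)methyl]-3,5-dihydroxy-4-methyl-4-(3-methylbut-2-en-1-yl)cyclohexa-2,5-dien-1-one, via 6-methylene trione 12 (not isolated)
Conditions: 4 (1.5 equiv), AcOH (cat.), 1,4-dioxane, 70 °C, N2 sweep
Reagents that add atoms: none
Why: Mannich-base exchange: retro-Michael loss of Me2NH gives the 2-methylene-1,3-dione 12, which is trapped in a Michael/Friedel–Crafts C-alkylation by the only free ring carbon of 4; no bond at the quaternary carbon is touched, so (R) is retained.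

## Compound list

1 | 2-methylbenzene-1,3,5-triol | Cc1c(O)cc(O)cc1O | starting material
2 | butanoic acid | CCCC(=O)O | starting material
3 | 1-(2,4,6-trihydroxy-3-methylphenyl)butan-1-one | CCCC(=O)c1c(O)cc(O)c(C)c1O | intermediate
4 | 1-(2,6-dihydroxy-4-methoxy-3-methylphenyl)butan-1-one (aspidinol) | CCCC(=O)c1c(O)cc(OC)c(C)c1O | intermediate
5 | N,N-dimethylmethyleneiminium chloride | C=[N+](C)C.[Cl-] | starting material
6 | 1-{3-[(dimethylamino)methyl]-2,4,6-trihydroxy-5-methylphenyl}butan-1-one | CCCC(=O)c1c(O)c(CN(C)C)c(O)c(C)c1O | intermediate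
7 | 1-chloro-3-methylbut-2-ene | CC(C)=CCCl | starting material
8 | (3-methylbut-2-en-1-yl)magnesium chloride | CC(C)=CC[Mg]Cl | intermediate
9 | trimethyl(2-methylbut-3-en-2-yl)silane | C=CC(C)(C)[Si](C)(C)C | intermediate
10 | acetoxy[4-butanoyl-2-[(dimethylamino)methyl]-3,5-dihydroxy-6-methylphenoxy]{2,6-bis[1-oxo-1-(2,4,6-trimethylanilino)propan-2-yloxy]phenyl}-λ3-iodane (one enantiomer, drawn without the configuration of its lactamide arms) | CCCC(=O)c1c(O)c(CN(C)C)c(OI(OC(C)=O)c2c(OC(C)C(=O)Nc3c(C)cc(C)cc3C)cccc2OC(C)C(=O)Nc2c(C)cc(C)cc2C)c(C)c1O | intermediate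
11 | (4R)-2-butanoyl-6-[(dimethylamino)methyl]-3,5-dihydroxy-4-methyl-4-(3-methylbut-2-en-1-yl)cyclohexa-2,5-dien-1-one | CCCC(=O)C1=C(O)[C@](C)(CC=C(C)C)C(O)=C(CN(C)C)C1=O | intermediate
12 | (4S)-2-butanoyl-3-hydroxy-4-methyl-6-methylidene-4-(3-methylbut-2-en-1-yl)cyclohex-2-ene-1,5-dione (same spatial arrangement as 11; the descriptor changes by CIP only) | CCCC(=O)C1=C(O)[C@](C)(CC=C(C)C)C(=O)C(=C)C1=O | intermediate
13 | (4R)-2-butanoyl-6-[(3-butanoyl-2,4-dihydroxy-6-methoxy-5-methylphenyl)methyl]-3,5-dihydroxy-4-methyl-4-(3-methylbut-2-en-1-yl)cyclohexa-2,5-dien-1-one | CCCC(=O)C1=C(O)[C@](C)(CC=C(C)C)C(O)=C(Cc2c(O)c(C(=O)CCC)c(O)c(C)c2OC)C1=O | target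

## Step count and risks

Total step count: 6. Longest linear sequence: 4 (steps 1, 3, 5, 6).

The three steps most likely to fail:

**Step 5.** The level of asymmetric induction with an external carbon nucleophile is unproven. Acetate or HFIP may compete with 9 for the enolonium carbon. Fallback: setting out from 3, a Mannich reaction with aqueous formaldehyde and (S)-N-methyl-1-phenylethylamine (EtOH, rt) gives 1-[2,4,6-trihydroxy-3-methyl-5-({methyl[(1S)-1-phenylethyl]amino}methyl)phenyl]butan-1-one F1. This is dearomatised with achiral PhI(OAc)2 and 9 (CH2Cl2–HFIP–AcOH, −40 °C), so the covalently bound chiral ammonium group next to the iodine-bearing oxygen is the only stereocontrol element. The two diastereomers are separated by crystallisation or chromatography to give (4R)-2-butanoyl-3,5-dihydroxy-4-methyl-4-(3-methylbut-2-en-1-yl)-6-({methyl[(1S)-1-phenylethyl]amino}methyl)cyclohexa-2,5-dien-1-one F2, with the configuration secured by X-ray. Under the step-6 conditions F2 loses the auxiliary amine and comes back to the route at 12, which goes on to 13.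

**Step 6.** Amine loss may be slow, or 12 may self-condense or give the symmetric ring-A dimer before 4 captures it. Fallback: setting out from 11, treatment with sodium p-toluenesulfinate (3 equiv) in HCO2H–H2O at 40 °C exchanges the amine for sulfinate. This gives the crystalline (4S)-2-butanoyl-3,5-dihydroxy-4-methyl-4-(3-methylbut-2-en-1-yl)-6-{[(4-methylphenyl)sulfonyl]methyl}cyclohexa-2,5-dien-1-one F3 (same spatial arrangement as 11; the descriptor changes because sulfur outranks oxygen). F3 is added at 0 °C to 4 (1.5 equiv) pre-treated with Cs2CO3 (3 equiv) in THF. Base-induced loss of sulfinate then regenerates 12 at low temperature in the presence of the aryl anion, so the fallback comes back to the route at 12 and on to 13.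

**Step 4.** Silylation may give too much linear prenylsilane, which is the more nucleophilic isomer and would deliver a reverse-prenyl group in step 5. Fallback: setting out from 6, step 5 is run with commercial allyltrimethylsilane in place of 9 to give (4R)-2-butanoyl-6-[(dimethylamino)methyl]-3,5-dihydroxy-4-methyl-4-(prop-2-en-1-yl)cyclohexa-2,5-dien-1-one F4. F4 and 4 under the step-6 conditions give (4R)-2-butanoyl-6-[(3-butanoyl-2,4-dihydroxy-6-methoxy-5-methylphenyl)methyl]-3,5-dihydroxy-4-methyl-4-(prop-2-en-1-yl)cyclohexa-2,5-dien-1-one F5. Cross-metathesis of F5 with 2-methylbut-2-ene (Grubbs II 5 mol %, CH2Cl2, 40 °C) converts allyl into prenyl and comes back to the route at 13.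

## Further compounds

F1 | step 5 | 1-[2,4,6-trihydroxy-3-methyl-5-({methyl[(1S)-1-phenylethyl]amino}methyl)phenyl]butan-1-one | CCCC(=O)c1c(O)c(CN(C)[C@@H](C)c2ccccc2)c(O)c(C)c1O
F2 | step 5 | (4R)-2-butanoyl-3,5-dihydroxy-4-methyl-4-(3-methylbut-2-en-1-yl)-6-({methyl[(1S)-1-phenylethyl]amino}methyl)cyclohexa-2,5-dien-1-one | CCCC(=O)C1=C(O)[C@](C)(CC=C(C)C)C(O)=C(CN(C)[C@@H](C)c2ccccc2)C1=O
F3 | step 6 | (4S)-2-butanoyl-3,5-dihydroxy-4-methyl-4-(3-methylbut-2-en-1-yl)-6-{[(4-methylphenyl)sulfonyl]methyl}cyclohexa-2,5-dien-1-one | CCCC(=O)C1=C(O)[C@](C)(CC=C(C)C)C(O)=C(CS(=O)(=O)c2ccc(C)cc2)C1=O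
F4 | step 4 | (4R)-2-butanoyl-6-[(dimethylamino)methyl]-3,5-dihydroxy-4-methyl-4-(prop-2-en-1-yl)cyclohexa-2,5-dien-1-one | CCCC(=O)C1=C(O)[C@](C)(CC=C)C(O)=C(CN(C)C)C1=O
F5 | step 4 | (4R)-2-butanoyl-6-[(3-butanoyl-2,4-dihydroxy-6-methoxy-5-methylphenyl)methyl]-3,5-dihydroxy-4-methyl-4-(prop-2-en-1-yl)cyclohexa-2,5-dien-1-one | CCCC(=O)C1=C(O)[C@](C)(CC=C)C(O)=C(Cc2c(O)c(C(=O)CCC)c(O)c(C)c2OC)C1=O
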